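0.320 M of electrophile is what the amines can carry here, and the flasks are charged on both sides of that line.

| flask | electrophile | nucleophile | free base | time |
|---|---|---|---|---|
| Monday's | 0.20 M | 0.320 M | 0.320 M | 6.0 h |
| Saturday's | 0.25 M | 0.320 M | 0.320 M | 6.0 h |
| Sunday's | 0.40 M | 0.320 M | 0.320 M | 6.0 h |
| Friday's | 0.60 M | 0.320 M | 0.320 M | 6.0 h |
| Tuesday's | 1.0 M | 0.320 M | 0.320 M | 6.0 h |

    electrophile + nucleophile → acid set free + target (k1 = 13.7 L mol⁻¹ h⁻¹)
    free base + target → over-reaction product (k2 = 1.17 L mol⁻¹ h⁻¹)
    acid set free + free base ⇌ salt of the base, settled at all times (K3 = 1890 L mol⁻¹)
    nucleophile + acid set free ⇌ protonated nucleophile, settled at all times (K4 = 13400 L mol⁻¹)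

- "hardly changes" means that all values lie within two and a half points (for a concentration: within two and a half percent of the largest)
- run time (Monday's): 6.0 h

- amount of target at the end, in percent of the electrophile charged for Monday's, Saturday's, Sunday's, Friday's, Tuesday's, in this order
- the course of these numbers from the first flask to the last (rises all the way / rises, then falls / falls all the way / falls, then rises / hardly changes)

Each conversion of electrophile uses one nucleophile and frees one acid. The two fast balances are strong: at the start, equilibrium constant times amine is 4300 for the nucleophile and 600 for the free base. I therefore take the acid set free as bound to one amine or the other, and each conversion costs two amines. That gives me one number per flask, the amine ceiling: the nucleophile and free base charged, divided by two, as a fraction of the electrophile charged.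

| Flask | Amine ceiling |
|---|---|
| Monday's | 160% |
| Saturday's | 128% |
| Sunday's | 80.0% |
| Friday's | 53.3% |
| Tuesday's | 32.0% |

Above one, the charged amines cover the electrophile, and free base beyond that can attack target. Below one, the amines are the limiting reagent and the ceiling caps the yield. In Monday's flask, at charged levels, the electrophile's half-life is 0.16 h and the target's is 1.9 h. Target therefore forms early and then sits through 3.24 of its own half-lives, counted at charged free base. My reckoning stops at a shape: the row rises while the ceiling stands above one and falls below it. I commit to no yields for the low charges.

The forecast gives 35%, 40%, 41%, 36% and 25%, with the course rises, then falls. For the fall it says “the excess electrophile cannot be converted”.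

The flasks end at 35.8%, 41.2%, 39.9%, 32.5% and 22.8%, with the course rises, then falls. The row turns at a reading of 0.30 M. The forecast stands within its tolerance.

Each over-reaction takes one free base from the amines, so the ceiling drops by the over-reaction product divided by two. Tuesday's flask holds 6.42% of that product, which lowers its ceiling to 28.8%, and it converts 29.2%, with 0.0164 M of acid set free still unbound at the end. Friday's flask holds 13.7%, which gives 46.5%, and it converts 46.2%. Monday's flask stands low mainly because of the step from free base and target to over-reaction product: in the run without that step, Monday's target ends at 98.3% instead of 35.8%.

The numbers of this flask are invented, and the outcome is calculated.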